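**Retrosynthetic overview**
1. Target 27 ⇒ tert-butyl heptelidate 21 (spiro-epoxide) plus gliocladic acid 25. The carboxylate opens the epoxide at CH2, and the tert-butyl ester is removed last.
2. Both 21 and 25 ⇒ one common allylic alcohol 10, [(3R,4R)-3-vinyl-4-isopropylcyclohex-1-enyl]methanol.
3. Key C–C bond (C9a–C1 of 21): a [2,3] shift of the alkoxy(dimethylamino)carbene made from 10 and DMF acetal. A formate-level carbon acts as a carbamoyl anion equivalent on an allylic C–O electrophile. The shift sets C9a and creates the exocyclic methylene.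
4. Ring order: cyclohexene first (organocatalytic Michael/aldol to (R)-cryptone 5), oxepinone second (ring-closing metathesis), oxirane last (dihydroxylation and closure). Acid 25 comes from 10 by cross-metathesis.

Assumption: all numbered starting materials are catalogue items. The roughly 90% ee from step 1 is upgraded in step 12, where the minor heterochiral diastereomer is removed by chromatography.

**Route**

Step 1
Reactants: 1 3-methylbutanal; 2 but-3-en-2-one
Product: 3 (2R)-5-oxo-2-(propan-2-yl)hexanal
Conditions: (R)-2-(methoxydiphenylmethyl)pyrrolidine (5 mol %), ethyl 3,4-dihydroxybenzoate (20 mol %), neat, 4 °C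
Reagents that add atoms: none
Why: Enamine-catalysed asymmetric Michael addition, in which the E-enamine of 1 is shielded on one face by the CPh2OMe group of the (R)-pyrrolidine, so the hydrogen-bond-activated enone 2 adds to the open face and sets C2 as R.

Step 2
Reactants: 3 (2R)-5-oxo-2-(propan-2-yl)hexanal
Product: 5 (4R)-4-(propan-2-yl)cyclohex-2-en-1-one [(R)-cryptone], via aldol 4 (not isolated)
Conditions: LiOH (0.2 equiv), i-PrOH, rt
Reagents that add atoms: none
Why: Intramolecular aldol condensation, in which the methyl-ketone enolate closes the six-membered ring on the aldehyde and aldol 4 loses water by E1cB, while the mild catalytic base leaves the γ-stereocentre (now C4, R) untouched.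

Step 3
Reactants: 5 (R)-cryptone; 6 vinylmagnesium bromide
Product: 8 (3R,4R)-3-ethenyl-4-(propan-2-yl)cyclohex-1-en-1-yl trifluoromethanesulfonate, via bromomagnesium enolate 7 (not isolated)
Conditions: 6 (1.3 equiv), CuBr·SMe2 (10 mol %), THF, −78 °C; then PhNTf2 (1.3 equiv), DMPU, −78 °C to rt
Reagents that add atoms: N-phenylbis(trifluoromethanesulfonimide) (PhNTf2), O=S(=O)(N(c1ccccc1)S(=O)(=O)C(F)(F)F)C(F)(F)F
Why: Copper-catalysed conjugate addition followed by enolate O-triflation, in which the vinylcopper species attacks C3 anti to the neighbouring isopropyl group (3,4-trans, new centre R) and trapping of enolate 7 locks the double bond at C1=C2.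

Step 4
Reactants: 8 enol triflate; 9 (tributylstannyl)methanol
Product: 10 [(3R,4R)-3-ethenyl-4-(propan-2-yl)cyclohex-1-en-1-yl]methanol
Conditions: 9 (1.3 equiv), Pd(PPh3)4 (5 mol %), LiCl (3 equiv), 1,4-dioxane, 95 °C
Reagents that add atoms: none
Why: Stille-type cross-coupling in which zerovalent palladium inserts into the C–OTf bond and the stannane delivers CH2OH as a hydroxymethyl anion equivalent, with LiCl speeding transmetalation and no stereocentre touched.

Step 5 (key step)
Reactants: 10 allylic alcohol; 11 N,N-dimethylformamide dimethyl acetal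
Product: 14 (1S,2R,3R)-2-ethenyl-N,N-dimethyl-6-methylidene-3-(propan-2-yl)cyclohexane-1-carboxamide, via mixed amide acetal 12 (not isolated), via alkoxy(amino)carbene 13 (not isolated)
Conditions: 11 (6 equiv, in portions), o-xylene, 145 °C, MeOH stripped through 4 Å sieves, 36 h
Reagents that add atoms: none
Why: Büchi [2,3]-sigmatropic rearrangement, in which acetal exchange gives 12, thermal loss of methanol gives the nucleophilic carbene 13 (a carbamoyl anion equivalent, so a normally electrophilic formate-level carbon bonds to the electrophilic terminus of an allylic C–O system), and the concerted suprafacial shift delivers C(=O)NMe2 to the ring CH= carbon on the face opposite the vinyl group, setting C1 of 14 as S (all-trans, all-equatorial) and leaving the exocyclic methylene.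

Step 6
Reactants: 14 amide; 15 tert-butyl 2-(bromomethyl)prop-2-enoate
Product: 17 2-(tert-butoxycarbonyl)prop-2-en-1-yl (1S,2R,3R)-2-ethenyl-6-methylidene-3-(propan-2-yl)cyclohexane-1-carboxylate, via O-allyl iminium ether triflate 16 (not isolated)
Conditions: 15 (1.5 equiv), AgOTf (1.5 equiv), 4 Å MS, CH2Cl2, dark, −20 °C to rt; then THF–aq NaH2PO4 (pH 4.5), rt
Reagents that add atoms: water, O; silver trifluoromethanesulfonate, [Ag+].[O-]S(=O)(=O)C(F)(F)F (counter-ion of 16 only)
Why: Proposed new method: silver-assisted O-allylation of the tertiary amide by the activated allylic bromide 15 (SN2 and SN2' attack give the same product) forms iminium ether 16, whose mildly acidic hydrolysis expels protonated dimethylamine rather than the alcohol and so hands the acyl group to the allyl oxygen, with C1 untouched because no base is present (a base would form the ketene N,O-acetal and trigger a Claisen shift); the closest known reaction type is the Meerwein-salt or MeOTf O-alkylation–hydrolysis of tertiary amides to esters.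

Step 7
Reactants: 17 triene ester
Product: 18 tert-butyl (5aS,6R,9aS)-9-methylidene-1-oxo-6-(propan-2-yl)-1,3,5a,6,7,8,9,9a-octahydro-2-benzoxepine-4-carboxylate
Conditions: second-generation Hoveyda–Grubbs catalyst (5 mol %), 1,4-benzoquinone (10 mol %), toluene (2 mM), 80 °C
Reagents that add atoms: none
Why: Ring-closing metathesis, in which the catalyst loads on the monosubstituted vinyl group and closes onto the tethered 1,1-disubstituted acrylate, the seven-membered ring forces the ring carbon and CH2O cis on the new trisubstituted alkene, and the hindered exocyclic methylene stays out of the reaction.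

Step 8
Reactants: 18 methylidene lactone
Product: 19 tert-butyl (5aS,6R,9S,9aS)-9-hydroxy-9-(hydroxymethyl)-1-oxo-6-(propan-2-yl)-1,3,5a,6,7,8,9,9a-octahydro-2-benzoxepine-4-carboxylate
Conditions: OsO4 (2 mol %), NMO (1.3 equiv), citric acid (0.75 equiv), t-BuOH–H2O 1:1, 0 °C; used at once
Reagents that add atoms: 4-methylmorpholine N-oxide, C[N+]1([O-])CCOCC1; water, O
Why: Catalytic OsO4/NMO syn-dihydroxylation, in which OsO4 selects the electron-rich 1,1-disubstituted alkene over the ester-conjugated one and, being bulky, approaches the methylenecyclohexane from the equatorial face away from the syn-axial hydrogens at C5a and C7, so OH ends up equatorial and CH2OH axial (C9 = S), while citric acid keeps the medium slightly acidic so the new primary alcohol does not translactonise.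

Step 9
Reactants: 19 diol
Product: 21 tert-butyl (5aS,6R,9S,9aS)-1-oxo-6-(propan-2-yl)-3,5a,6,7,8,9a-hexahydro-1H-spiro[2-benzoxepine-9,2'-oxirane]-4-carboxylate (tert-butyl heptelidate), via primary mesylate 20 (not isolated)
Conditions: MsCl (1.1 equiv), 2,4,6-collidine (3 equiv), CH2Cl2, 0 °C; then DBU (1.5 equiv), 0 °C
Reagents that add atoms: methanesulfonyl chloride, CS(=O)(=O)Cl (its atoms stay in 20 only)
Why: Selective sulfonylation of the primary alcohol followed by intramolecular Williamson-type 3-exo-tet closure by the tertiary oxygen, in which the C9–O bond is never broken so the configuration from step 8 is kept.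

Step 10
Reactants: 10 allylic alcohol; 22 ethyl 2-(hydroxymethyl)prop-2-enoate
Product: 23 ethyl (2E)-2-(hydroxymethyl)-3-[(1R,6R)-3-(hydroxymethyl)-6-(propan-2-yl)cyclohex-2-en-1-yl]prop-2-enoate (ethyl gliocladate)
Conditions: 22 (5 equiv), second-generation Hoveyda–Grubbs catalyst (2 × 5 mol %), 1,4-benzoquinone (10 mol %), CH2Cl2, 40 °C, Ar sparge
Reagents that add atoms: none
Why: Olefin cross-metathesis between the monosubstituted vinyl group of 10 and an excess of the slowly homodimerising acrylate 22, in which the trisubstituted ring alkene is inert and the thermodynamically preferred E isomer forms (ring carbon trans to the ester, cis to CH2OH).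

Step 11
Reactants: 23 ethyl gliocladate
Product: 25 (2E)-2-(hydroxymethyl)-3-[(1R,6R)-3-(hydroxymethyl)-6-(propan-2-yl)cyclohex-2-en-1-yl]prop-2-enoic acid (gliocladic acid), via lithium gliocladate 24 (not isolated)
Conditions: LiOH (3 equiv), THF–H2O 3:1, rt; then 1 M HCl to pH 3
Reagents that add atoms: lithium hydroxide, [Li+].[OH-]
Why: Saponification of the only ester in the molecule, which touches neither the alkene geometry nor the two ring stereocentres.

Step 12
Reactants: 21 tert-butyl heptelidate; 25 gliocladic acid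
Product: 26 tert-butyl (5aS,6R,9S,9aS)-9-hydroxy-9-({[(2E)-2-(hydroxymethyl)-3-[(1R,6R)-3-(hydroxymethyl)-6-(propan-2-yl)cyclohex-2-en-1-yl]prop-2-enoyl]oxy}methyl)-1-oxo-6-(propan-2-yl)-1,3,5a,6,7,8,9,9a-octahydro-2-benzoxepine-4-carboxylate
Conditions: 25 (1.5 equiv), Cs2CO3 (20 mol %), DMF, 55 °C
Reagents that add atoms: none
Why: Base-catalysed SN2 ring opening of the 2,2-disubstituted epoxide by the carboxylate at the unhindered CH2 terminus, in which the excess free acid reprotonates the tertiary alkoxide, the neutral alcohols of 25 cannot compete with its carboxylate, and C9 keeps its C–O bond and configuration.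

Step 13
Reactants: 26 tert-butyl ester
Product: 27 target CNP0361406.2
Conditions: TFA–CH2Cl2 1:4, 0 °C, 2 h; brief aq NaHCO3 wash, then pH 3
Reagents that add atoms: none
Why: Acidolysis of the tert-butyl ester through the tert-butyl cation (lost as isobutene), while at 0 °C the lactone, the acrylate ester, the primary allylic alcohols and the inductively deactivated tertiary alcohol are left alone.

**Compound list**
1 | 3-methylbutanal | CC(C)CC=O | starting material
2 | but-3-en-2-one | CC(=O)C=C | starting material
3 | (2R)-5-oxo-2-(propan-2-yl)hexanal | CC(C)[C@@H](CCC(C)=O)C=O | intermediate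
4 | (4R)-3-hydroxy-4-(propan-2-yl)cyclohexan-1-one (carbinol epimers, not isolated) | CC(C)[C@H]1CCC(=O)CC1O | intermediate
5 | (4R)-4-(propan-2-yl)cyclohex-2-en-1-one, (R)-cryptone | CC(C)[C@H]1CCC(=O)C=C1 | intermediate
6 | vinylmagnesium bromide | C=C[Mg]Br | starting material
7 | bromomagnesium (3R,4R)-3-ethenyl-4-(propan-2-yl)cyclohex-1-en-1-olate (not isolated) | CC(C)[C@H]1CCC(O[Mg]Br)=C[C@@H]1C=C | intermediate
8 | (3R,4R)-3-ethenyl-4-(propan-2-yl)cyclohex-1-en-1-yl trifluoromethanesulfonate | CC(C)[C@H]1CCC(OS(=O)(=O)C(F)(F)F)=C[C@@H]1C=C | intermediate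
9 | (tributylstannyl)methanol | CCCC[Sn](CO)(CCCC)CCCC | starting material
10 | [(3R,4R)-3-ethenyl-4-(propan-2-yl)cyclohex-1-en-1-yl]methanol | CC(C)[C@H]1CCC(CO)=C[C@@H]1C=C | intermediate
11 | N,N-dimethylformamide dimethyl acetal | COC(OC)N(C)C | starting material
12 | mixed amide acetal of 10, ROCH(OMe)NMe2 (acetal epimers, not isolated) | CC(C)[C@H]1CCC(COC(OC)N(C)C)=C[C@@H]1C=C | intermediate
13 | (dimethylamino){[(3R,4R)-3-ethenyl-4-(propan-2-yl)cyclohex-1-en-1-yl]methoxy}carbene (not isolated) | CC(C)[C@H]1CCC(CO[C]N(C)C)=C[C@@H]1C=C | intermediate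
14 | (1S,2R,3R)-2-ethenyl-N,N-dimethyl-6-methylidene-3-(propan-2-yl)cyclohexane-1-carboxamide | CC(C)[C@H]1CCC(=C)[C@@H](C(=O)N(C)C)[C@@H]1C=C | intermediate
15 | tert-butyl 2-(bromomethyl)prop-2-enoate | C=C(CBr)C(=O)OC(C)(C)C | starting material
16 | O-[2-(tert-butoxycarbonyl)allyl] iminium ether triflate of 14 (not isolated) | CC(C)[C@H]1CCC(=C)[C@@H](C(OCC(=C)C(=O)OC(C)(C)C)=[N+](C)C)[C@@H]1C=C.[O-]S(=O)(=O)C(F)(F)F | intermediate
17 | 2-(tert-butoxycarbonyl)prop-2-en-1-yl (1S,2R,3R)-2-ethenyl-6-methylidene-3-(propan-2-yl)cyclohexane-1-carboxylate | CC(C)[C@H]1CCC(=C)[C@@H](C(=O)OCC(=C)C(=O)OC(C)(C)C)[C@@H]1C=C | intermediate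
18 | tert-butyl (5aS,6R,9aS)-9-methylidene-1-oxo-6-(propan-2-yl)-1,3,5a,6,7,8,9,9a-octahydro-2-benzoxepine-4-carboxylate | CC(C)[C@H]1CCC(=C)[C@H]2C(=O)OCC(C(=O)OC(C)(C)C)=C[C@H]12 | intermediate
19 | tert-butyl (5aS,6R,9S,9aS)-9-hydroxy-9-(hydroxymethyl)-1-oxo-6-(propan-2-yl)-octahydro-2-benzoxepine-4-carboxylate | CC(C)[C@H]1CC[C@@](O)(CO)[C@H]2C(=O)OCC(C(=O)OC(C)(C)C)=C[C@H]12 | intermediate
20 | primary methanesulfonate of 19 (not isolated) | CC(C)[C@H]1CC[C@@](O)(COS(C)(=O)=O)[C@H]2C(=O)OCC(C(=O)OC(C)(C)C)=C[C@H]12 | intermediate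
21 | tert-butyl heptelidate, (5aS,6R,9S,9aS) spiro-epoxide | CC(C)[C@H]1CC[C@@]2(CO2)[C@H]3C(=O)OCC(C(=O)OC(C)(C)C)=C[C@H]13 | intermediate
22 | ethyl 2-(hydroxymethyl)prop-2-enoate | CCOC(=O)C(=C)CO | starting material
23 | ethyl gliocladate, (2E,1R,6R) | CCOC(=O)/C(=C/[C@H]1C=C(CO)CC[C@@H]1C(C)C)CO | intermediate
24 | lithium gliocladate (not isolated) | [Li+].[O-]C(=O)/C(=C/[C@H]1C=C(CO)CC[C@@H]1C(C)C)CO | intermediate
25 | gliocladic acid, (2E,1R,6R) | OC(=O)/C(=C/[C@H]1C=C(CO)CC[C@@H]1C(C)C)CO | intermediate
26 | tert-butyl ester of the target | CC(C)[C@H]1CC[C@@](O)(COC(=O)/C(=C/[C@H]2C=C(CO)CC[C@@H]2C(C)C)CO)[C@H]2C(=O)OCC(C(=O)OC(C)(C)C)=C[C@H]12 | intermediate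
27 | CNP0361406.2 | CC(C)[C@H]1CC[C@@](O)(COC(=O)/C(=C/[C@H]2C=C(CO)CC[C@@H]2C(C)C)CO)[C@H]2C(=O)OCC(C(=O)O)=C[C@H]12 | target

**Step count and risks**

Total step count: 13. Longest linear sequence: 11 (steps 1–9, 12, 13). The gliocladic branch (steps 10 and 11) leaves the main line at 10.

Step 5 is the most exposed step. At 145 °C the activated alcohol can lose DMF by 1,4-elimination through the doubly allylic C3–H. It can also be O-methylated, or it can rearrange with imperfect facial control. The fallback makes the same bond but inverts the polarity of the other partner, setting out from 10. PdCl2 (5 mol %), PPh3 (20 mol %), ZnEt2 (3.5 equiv) and CO2 (1 atm) in THF at 40 °C ionise the allylic alcohol. Ethyl transfer from zinc turns the electrophilic π-allylpalladium complex into a nucleophilic σ-allyl metal species. This species attacks CO2 through its ring γ-carbon, anti to the vinyl group, to give (1S,2R,3R)-2-ethenyl-6-methylidene-3-(propan-2-yl)cyclohexane-1-carboxylic acid F1. Alkylation of F1 with 15 (Cs2CO3, DMF, rt) comes back to the route at 17.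

Step 6 may stall at the O-allylation, because the amide is hindered and silver binds to the alkenes. It may also return 14 on hydrolysis. The fallback sets out from 14 and separates activation from allyl transfer. MeOTf (CH2Cl2, rt) gives the O-methyl iminium ether triflate F2. Aqueous NaH2PO4 hydrolyses F2 to the methyl ester F3. Me3SnOH (1,2-dichloroethane, 70 °C) cleaves F3 without epimerisation to the carboxylic acid F1. Cs2CO3 and 15 in DMF then come back at 17.

Step 10 couples a vinyl group on a doubly flanked ring carbon with a 1,1-disubstituted acrylate. It may give little conversion or cause alkene migration. The fallback builds the alkene from a carbonyl group instead and sets out from 8, whose enol triflate alkene is too electron-poor to be oxidised.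
- OsO4 (cat.), NaIO4 and 2,6-lutidine in dioxane–water cleave only the vinyl group, giving the aldehyde F4.
- The vinylalane F5 is made from ethyl propiolate with i-Bu2AlH and NMO in THF at 0 °C. It adds to F4 to give the Morita–Baylis–Hillman-type alcohol F6.
- Ac2O/DMAP converts F6 into the secondary acetate F7.
- DABCO in THF–aqueous NaHCO3 transposes F7 by two SN2' displacements to the primary (E)-allylic alcohol F8.
- The coupling of step 4 (9, Pd(PPh3)4, LiCl, dioxane) applied to F8 comes back to the route at 23.

**Further compounds**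
F1 | step 5 | (1S,2R,3R)-2-ethenyl-6-methylidene-3-(propan-2-yl)cyclohexane-1-carboxylic acid | CC(C)[C@H]1CCC(=C)[C@@H](C(=O)O)[C@@H]1C=C
F2 | step 6 | O-methyl iminium ether triflate of 14 | CC(C)[C@H]1CCC(=C)[C@@H](C(OC)=[N+](C)C)[C@@H]1C=C.[O-]S(=O)(=O)C(F)(F)F
F3 | step 6 | methyl (1S,2R,3R)-2-ethenyl-6-methylidene-3-(propan-2-yl)cyclohexane-1-carboxylate | CC(C)[C@H]1CCC(=C)[C@@H](C(=O)OC)[C@@H]1C=C
F4 | step 10 | (1R,6R)-6-(propan-2-yl)-3-(trifluoromethanesulfonyloxy)cyclohex-2-ene-1-carbaldehyde | CC(C)[C@H]1CCC(OS(=O)(=O)C(F)(F)F)=C[C@@H]1C=O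
F5 | step 10 | ethyl 2-[bis(2-methylpropyl)alumanyl]prop-2-enoate | CCOC(=O)C(=C)[Al](CC(C)C)CC(C)C
F6 | step 10 | ethyl 2-{hydroxy[(1R,6R)-6-(propan-2-yl)-3-(trifluoromethanesulfonyloxy)cyclohex-2-en-1-yl]methyl}prop-2-enoate (carbinol epimers) | CCOC(=O)C(=C)C(O)[C@H]1C=C(OS(=O)(=O)C(F)(F)F)CC[C@@H]1C(C)C
F7 | step 10 | acetate of F6 | CCOC(=O)C(=C)C(OC(C)=O)[C@H]1C=C(OS(=O)(=O)C(F)(F)F)CC[C@@H]1C(C)C
F8 | step 10 | ethyl (2E)-2-(hydroxymethyl)-3-[(1S,6R)-6-(propan-2-yl)-3-(trifluoromethanesulfonyloxy)cyclohex-2-en-1-yl]prop-2-enoate | CCOC(=O)/C(=C/[C@H]1C=C(OS(=O)(=O)C(F)(F)F)CC[C@@H]1C(C)C)CO
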